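In a one-step world substrate simply turns into product, and a recipe can change the timing but not the yield. These runs show something else.

| setting | dawn | noon | summer | midnight | south-east | south | west | north-east | north-west |
|---|---|---|---|---|---|---|---|---|---|
| substrate | 0.0020 M | 0.0020 M | 0.0020 M | 0.0020 M | 0.0020 M | 0.0020 M | 0.0020 M | 0.0020 M | 0.0020 M |
| first nucleophile | 3 mM | 3 mM | 3 mM | 6 mM | 3.00 mM (fed, over 3.0 min) | 3.00 mM (fed, over 3.0 min) | 3.00 mM (fed, over 50 s) | 3.00 mM | 3.00 mM |
| second nucleophile | 2 mM | 2.8 mM | 4.4 mM | 2 mM | 2.00 mM | 2.00 mM | 2.00 mM | 2.00 mM | 2.00 mM |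
| temperature | 85 °C | 96 °C | 85 °C | 96 °C |  | 90 °C | 90 °C | 90 °C |  |
| remark | run made earlier | run made earlier | run made earlier | run made earlier | the addition at 70 °C, then warmed to 90 °C; the feed brings no volume worth counting | all else is in the flask from the start; the feed brings no volume worth counting | all else is in the flask from the start; the feed brings no volume worth counting | everything together at the start | everything together at the start at 70 °C, warmed to 90 °C at 3.0 min |
| time |  |  |  |  | 8.0 min | 8.0 min | 8.0 min | 8.0 min | 8.0 min |

| run | time / min | other capture product / % | target / % |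
|---|---|---|---|
| dawn | 1.00 | 52.6 | 7.0 |
| dawn | 2.50 | 71.4 | 8.3 |
| dawn | 3.00 | 73.9 | 8.8 |
| dawn | 5.00 | 75.5 | 8.0 |
| dawn | 6.00 | 75.4 | 8.7 |
| dawn | 8.00 | 75.7 | 7.4 |
| noon | 0.500 | 60.6 | 7.4 |
| noon | 0.833 | 72.7 | 8.4 |
| noon | 1.33 | 79.4 | 8.6 |
| noon | 2.00 | 80.8 | 6.6 |
| noon | 3.00 | 80.5 | 6.9 |
| noon | 4.00 | 80.0 | 8.3 |
| noon | 6.00 | 81.8 | 7.7 |
| summer | 1.00 | 58.9 | 3.4 |
| summer | 2.00 | 79.4 | 2.9 |
| summer | 3.00 | 86.1 | 2.5 |
| summer | 4.00 | 88.3 | 3.5 |
| summer | 5.00 | 89.1 | 2.9 |
| summer | 6.00 | 89.6 | 2.3 |
| midnight | 1.33 | 58.6 | 17.0 |
| midnight | 2.50 | 59.9 | 18.3 |
| midnight | 4.00 | 60.5 | 17.7 |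
| midnight | 5.00 | 60.7 | 17.7 |
| midnight | 6.00 | 60.7 | 18.2 |

(each reading ± 0.5 percentage points)

- the earlier runs were read with a standard deviation of 0.5 percentage points

- the flask that comes out highest in amount of other capture product, in percent of the substrate charged; "all alike" if 1.5 percentage points covers them all (south-east / south / west / north-east / north-west / all alike)
- amount of other capture product at the end, in percent of the substrate charged, south-east
- amount of other capture product at the end, in percent of the substrate charged, south
- amount of other capture product at the end, in percent of the substrate charged, west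
- amount of other capture product at the end, in percent of the substrate charged, north-east
- amount of other capture product at the end, in percent of the substrate charged, north-west

From dawn to summer, second nucleophile rises from 2 mM to 4.4 mM. The plateau of other capture product climbs from 75.7 % to 89.6 %, yet the fraction of it reached at 1.00 min stays close, 69.5 % against 65.7 %. So we suppose that substrate first gives an intermediate, used as fast as it forms, and that the two nucleophiles share it.

Our rule is the share of second nucleophile, S·c(second nucleophile) / (S·c(second nucleophile) + c(first nucleophile)), where S is the selectivity factor, the capture rate of second nucleophile over that of first nucleophile per mM of each. Integrated, the rule says ln of the fraction of second nucleophile left equals S times ln of the fraction of first nucleophile left. We assume the remainder of the substrate went through first nucleophile, though dawn's target reads less than that remainder. Dawn gives 8.00 and midnight 6.65, so near 90 °C we take S = 7.33.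

The early readings give 1.19 /min at 85 °C and 2.70 /min at 96 °C. Their geometric mean puts the substrate lifetime at 0.559 min. After one lifetime, counting the substrate used as taken up by second nucleophile, roughly 0.736 mM of second nucleophile stands. South has then received 0.559 mM of first nucleophile and west 2.01 mM, while north-east was charged 3.00 mM at the start. Taking these amounts as what stands, with no loss of first nucleophile counted, the rough shares are 90.6 % in south, 72.8 % in west and 64.3 % in north-east, so in this reckoning south stands highest. Our readings stop at 85 °C, so we do not reckon the flasks started at 70 °C. We would charge south, feeding over 3.0 min.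

The forecast names south, with 88 % there, 80 % in west, 74 % in north-east, 79.3 % in south-east and 76 % in north-west: “Slow feeding keeps the first nucleophile scarce during the fast consumption”.

South ends highest, at 89.2 %, against 81.0 % in south-east, 80.9 % in west, 74.8 % in north-east and 78.4 % in north-west. In north-east at 0.596 min, the rate of making intermediate over the rate of using it up stands at 1.00. Read through S, the results give an effective ratio of first to second nucleophile: 0.890 in south and 2.47 in north-east.

    second nucleophile + intermediate → other capture product (k = 36000 /M/s, Ea = 12.0 kJ/mol)
    first nucleophile → decomposed reagent (k = 0.0220 /s, Ea = 96.0 kJ/mol)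
    substrate → intermediate (k = 0.0270 /s, Ea = 91.0 kJ/mol)
    substrate + target → side product (k = 18.0 /M/s, Ea = 47.0 kJ/mol)
    first nucleophile + intermediate → target (k = 7900 /M/s, Ea = 33.0 kJ/mol)
    first nucleophile ⇌ dormant form (K = 0.250, k = 0.280 /s, Ea = 90.0 kJ/mol, ΔH = −58.0 kJ/mol)
    (constants at 90 °C)

Now take north-east with 5.0 × 10⁻⁴ M of substrate, which makes 6.00 equiv of first nucleophile. S with the starting charges gives a share of 83.0 %. The computed flask gives 83.4 %, with 79.1 % of second nucleophile left.

The numbers in the tables were computed with made-up constants; scatter was added.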